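**Retrosynthetic overview**

Isochromene numbering is used: ring A = C4a, C5, C6, C7, C8, C8a; ring B = C1, O2, C3, C4, C4a, C8a. Ring B is a 4-alkylidene-4H-pyran whose O2–C3 unit is an enol ester of octanoic acid, and C1=C8a–C8=O and C4a=C5–C6=O are the conjugate-addition retrons of two ynones.
Enabling feature: C7 is quaternary (CH3, O-acyl) between the C6 and C8 carbonyls, so nothing can enolise or aromatise. An acyclic 2-acyloxy-2-methyl-1,3-dione carrying an ethynyl ketone (C8, C8a, C1) and a propynyl ketone (C6, C5, C4a, C4) is therefore a viable precursor, and C4 becomes a vinylogously acidic CH3 placed 1,6 to the ester carbon C3.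
Key disconnection: C4a–C8a and C3=C4 are formed in one pot from this bis-ynone and octanoic acid; ring A closes first (C8a onto C4a), ring B second (C4 onto C3, then dehydration).
C7 comes from (R)-lactic acid by Seebach self-regeneration of the stereocentre: the enolate aldol with 3-(trimethylsilyl)propynal brings in the C8 arm with retention, the lactate carboxyl becomes C6 (Weinreb amide, propynyl Grignard), and the decanoate is installed before either ynone exists.

Key step: step 8

**Route**

Step 1
Reactants: 1 (R)-lactic acid; 2 pivalaldehyde
Product: 3 (2R,5R)-2-tert-butyl-5-methyl-1,3-dioxolan-4-one (cis)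
Conditions: p-TsOH (cat.), H2SO4 (cat.), pentane, reflux, Dean–Stark trap; low-temperature crystallisation of the cis isomer
Reagents that add atoms: none
Why: Acid-catalysed acetalisation with water removal (Seebach dioxolanone formation) should favour the cis acetal, the new acetal centre being controlled by the lactate centre and upgraded by crystallisation.

Step 2
Reactants: 3 (2R,5R)-2-tert-butyl-5-methyl-1,3-dioxolan-4-one; 4 3-(trimethylsilyl)prop-2-ynal
Product: 7 (2R,5S)-2-tert-butyl-5-methyl-5-[1-(triethylsilyloxy)-3-(trimethylsilyl)prop-2-yn-1-yl]-1,3-dioxolan-4-one (both carbinol epimers), via lithium enolate 5 (not isolated), via lithium aldolate 6 (not isolated)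
Conditions: LiN(i-Pr)2, THF, −78 °C; then 4, −78 °C; then Et3SiOTf, −78 to −40 °C
Reagents that add atoms: triethylsilyl trifluoromethanesulfonate, CC[Si](CC)(CC)OS(=O)(=O)C(F)(F)F
Why: Seebach self-regeneration-of-stereocentres aldol addition, in which the ynal attacks the planar enolate anti to the tert-butyl group so that the new C–C bond replaces the original H with retention and fixes the future C7; silylation of the aldolate blocks retro-aldol cleavage, and the carbinol epimers converge on later oxidation.

Step 3
Reactants: 7 (2R,5S)-silyl-protected aldol adduct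
Product: 8 (2S)-2-hydroxy-N-methoxy-N,2-dimethyl-3-(triethylsilyloxy)-5-(trimethylsilyl)pent-4-ynamide
Conditions: MeNH(OMe)·HCl, i-PrMgCl, THF, −20 to 0 °C; aq. NH4Cl
Reagents that add atoms: N,O-dimethylhydroxylamine hydrochloride, CNOC.Cl
Why: Aminolysis of the acylal lactone by the chloromagnesium amide (Weinreb amide formation) should open the ring with loss of pivalaldehyde, and the quaternary centre has no α-hydrogen and cannot epimerise.

Step 4
Reactants: 8 hydroxy Weinreb amide; 9 decanoyl chloride
Product: 10 (2S)-1-[methoxy(methyl)amino]-2-methyl-1-oxo-3-(triethylsilyloxy)-5-(trimethylsilyl)pent-4-yn-2-yl decanoate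
Conditions: DMAP, Et3N, CH2Cl2, 0 to 40 °C
Reagents that add atoms: none
Why: DMAP-catalysed acylation of the tertiary alcohol with the acid chloride, placed here because no ynone is yet present that the free hydroxyl or the amine base could attack.

Step 5
Reactants: 10 decanoate Weinreb amide; 11 1-propynylmagnesium bromide
Product: 12 (4S)-4-methyl-5-oxo-3-(triethylsilyloxy)-1-(trimethylsilyl)octa-1,6-diyn-4-yl decanoate
Conditions: CH3C≡CMgBr (THF solution), THF, −20 to 0 °C; inverse quench into cold 1 M HCl
Reagents that add atoms: none
Why: Weinreb ketone synthesis, in which the alkynyl Grignard reagent adds once to give a chelated tetrahedral magnesium intermediate that releases the ynone only on work-up, while the hindered tert-alkyl decanoate should react much more slowly at low temperature.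

Step 6
Reactants: 12 silyl-protected butynone
Product: 13 (4S)-3-hydroxy-4-methyl-5-oxo-1-(trimethylsilyl)octa-1,6-diyn-4-yl decanoate (both carbinol epimers)
Conditions: HF·pyridine, pyridine, THF, 0 °C
Reagents that add atoms: none
Why: Fluoride cleavage of the secondary triethylsilyl ether under mildly acidic, pyridine-buffered conditions should leave the alkynylsilane, the ester and the ynone intact and disfavour base-induced acyl migration or oxa-Michael closure.

Step 7
Reactants: 13 propargylic alcohol
Product: 14 (4R)-4-methyl-3,5-dioxo-1-(trimethylsilyl)octa-1,6-diyn-4-yl decanoate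
Conditions: Dess–Martin periodinane, CH2Cl2, 0 °C to rt
Reagents that add atoms: none
Why: Dess–Martin oxidation of the propargylic alcohol to the ynone under near-neutral conditions, which also removes the undefined carbinol centre.

Step 8
Reactants: 14 silyl bis-ynone; 15 octanoic acid
Product: 20 (7R)-3-heptyl-7-methyl-6,8-dioxo-7,8-dihydro-6H-isochromen-7-yl decanoate (CNP0197863.1), via terminal diynone 16 (not isolated), via acyclic enol octanoate 17 (not isolated), via carbocyclic enol octanoate 18 (not isolated), via C-acylated triketone 19 (not isolated)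
Conditions: CsF, octanoic acid, MeCN, 0 °C; then DBU, 0 °C to rt; then CF3CO2H, rt
Reagents that add atoms: none
Why: Proposed new method: fluoride and the carboxylic acid protodesilylate the alkynylsilane, and the cesium octanoate so formed adds to the unsubstituted β-carbon C1 of the terminal ynone (base-catalysed carboxylic acid conjugate addition) to give the enol ester; under DBU, reversible addition of octanoate (or the amidine) at C1, or transient O-deacylation, turns C8a into an enolate carbon that closes ring A by 6-endo-dig Michael addition onto C4a of the butynone, as in Rauhut–Currier and other nucleophile-triggered tandem Michael cyclisations. The C4 methyl of the resulting cross-conjugated dienone is vinylogously acidic and 1,6 to the ester carbonyl C3, so its dienolate should attack C3 (6-exo-trig) in a vinylogous Baker–Venkataraman O-to-C acyl shift; acid then closes O2 onto C3 (6-exo-trig) and dehydrates to the C3=C4 enol ether, a Kostanecki–Robinson-type cyclodehydration that is the usual closing event of azaphilone pyrans, so ring B forms second. No stereocentre is created, and C7, quaternary and without α-hydrogen, cannot epimerise. The selectivities needed are carboxylate addition at C1 and not C4a (secured by the terminal, unsubstituted ynone and by forming the enol ester first under buffered conditions), C-closure and not O-closure at C4a (oxa-Michael adducts revert, the C–C bond does not), and the E enol ester geometry for acyl capture (equilibrated by reversible addition at C1), with the pyran as the thermodynamic sink.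

**Compound list**

1 | (R)-lactic acid | C[C@@H](O)C(=O)O | starting material
2 | pivalaldehyde | CC(C)(C)C=O | starting material
3 | (2R,5R)-2-tert-butyl-5-methyl-1,3-dioxolan-4-one | C[C@H]1O[C@@H](C(C)(C)C)OC1=O | intermediate
4 | 3-(trimethylsilyl)prop-2-ynal | C[Si](C)(C)C#CC=O | starting material
5 | lithium (2R)-2-tert-butyl-5-methyl-1,3-dioxol-4-olate (lithium enolate of 3, not isolated) | CC1=C([O-])O[C@H](C(C)(C)C)O1.[Li+] | intermediate
6 | lithium aldolate of 3 and 4 (not isolated) | C[C@@]1(C([O-])C#C[Si](C)(C)C)O[C@@H](C(C)(C)C)OC1=O.[Li+] | intermediate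
7 | (2R,5S)-2-tert-butyl-5-methyl-5-[1-(triethylsilyloxy)-3-(trimethylsilyl)prop-2-yn-1-yl]-1,3-dioxolan-4-one | C[C@@]1(C(O[Si](CC)(CC)CC)C#C[Si](C)(C)C)O[C@@H](C(C)(C)C)OC1=O | intermediate
8 | (2S)-2-hydroxy-N-methoxy-N,2-dimethyl-3-(triethylsilyloxy)-5-(trimethylsilyl)pent-4-ynamide | C[C@@](C(O[Si](CC)(CC)CC)C#C[Si](C)(C)C)(O)C(=O)N(C)OC | intermediate
9 | decanoyl chloride | CCCCCCCCCC(=O)Cl | starting material
10 | (2S)-1-[methoxy(methyl)amino]-2-methyl-1-oxo-3-(triethylsilyloxy)-5-(trimethylsilyl)pent-4-yn-2-yl decanoate | C[C@@](C(O[Si](CC)(CC)CC)C#C[Si](C)(C)C)(OC(=O)CCCCCCCCC)C(=O)N(C)OC | intermediate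
11 | 1-propynylmagnesium bromide | CC#C[Mg]Br | starting material
12 | (4S)-4-methyl-5-oxo-3-(triethylsilyloxy)-1-(trimethylsilyl)octa-1,6-diyn-4-yl decanoate | C[C@@](C(O[Si](CC)(CC)CC)C#C[Si](C)(C)C)(OC(=O)CCCCCCCCC)C(=O)C#CC | intermediate
13 | (4S)-3-hydroxy-4-methyl-5-oxo-1-(trimethylsilyl)octa-1,6-diyn-4-yl decanoate | C[C@@](C(O)C#C[Si](C)(C)C)(OC(=O)CCCCCCCCC)C(=O)C#CC | intermediate
14 | (4R)-4-methyl-3,5-dioxo-1-(trimethylsilyl)octa-1,6-diyn-4-yl decanoate | C[C@@](C(=O)C#C[Si](C)(C)C)(OC(=O)CCCCCCCCC)C(=O)C#CC | intermediate
15 | octanoic acid | CCCCCCCC(=O)O | starting material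
16 | (4S)-4-methyl-3,5-dioxoocta-1,6-diyn-4-yl decanoate (not isolated) | CCCCCCCCCC(=O)O[C@](C)(C(=O)C#CC)C(=O)C#C | intermediate
17 | (1E,4S)-4-(decanoyloxy)-4-methyl-3,5-dioxooct-1-en-6-yn-1-yl octanoate (not isolated) | CCCCCCCCCC(=O)O[C@](C)(C(=O)C#CC)C(=O)/C=C/OC(=O)CCCCCCC | intermediate
18 | (1R)-1,4-dimethyl-3-[(E)-(octanoyloxy)methylidene]-2,6-dioxocyclohex-4-en-1-yl decanoate (not isolated) | CCCCCCCCCC(=O)O[C@]1(C)C(=O)C=C(C)/C(=C\OC(=O)CCCCCCC)C1=O | intermediate
19 | (1R)-3-(hydroxymethylidene)-1-methyl-2,6-dioxo-4-(2-oxononyl)cyclohex-4-en-1-yl decanoate (present as its enolate, not isolated) | CCCCCCCCCC(=O)O[C@]1(C)C(=O)C=C(CC(=O)CCCCCCC)C(=CO)C1=O | intermediate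
20 | (7R)-3-heptyl-7-methyl-6,8-dioxo-7,8-dihydro-6H-isochromen-7-yl decanoate | CCCCCCCCCC(=O)O[C@]1(C)C(=O)C=C2C=C(CCCCCCC)OC=C2C1=O | target

**Step count and risks**

Total steps: 8. Longest linear sequence: 8 steps (1 → 3 → 7 → 8 → 10 → 12 → 13 → 14 → 20).

Steps most likely to fail:

1. Step 8 (proposed new method). The carbocyclisation may run with reversed donor and acceptor roles (octanoate adding at C4a and the C5 carbanion attacking C1) or stop at reversible O-closure. The C4 acyl capture may be outrun by loss of the labile enol-ester acyl group, by acyl exchange with the C7 decanoate, or by retro-Claisen opening of the 2-acyloxy-1,3-dione.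
Fallback, known reactions only, from 14 back to 18: AgNO3-catalysed protodesilylation in aqueous acetone should give 16. Dimethylamine (1 equiv, THF, −78 °C) should then add only to the terminal ynone to give the dimethylaminovinyl ketone F1, which makes C8a the only nucleophilic carbon. Gentle warming with a little acetic acid closes ring A by the enaminone-to-ynone Michael addition known as the first stage of the Bohlmann–Rahtz reaction, giving the aminomethylidene dienedione F2. Mild aqueous acid hydrolyses this to the hydroxymethylidene compound F3, and octanoyl chloride with pyridine O-acylates it to 18. From 18 the route continues as two ordinary operations, K2CO3 for the Baker–Venkataraman acyl shift to 19 and acid for the cyclodehydration to 20.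

2. Step 5. Chemoselectivity may be lost through attack of the alkynyl Grignard reagent on the decanoate carbonyl or through transfer of the decanoyl group to the magnesium hemiaminal alkoxide.
Fallback, from 8 back to 12, with the order inverted: 11 (3 equiv) is added to the Weinreb amide of 8 while the tertiary hydroxyl is masked as its magnesium alkoxide, which should give the α′-hydroxy ynone F4 after cold acidic work-up. F4 is then esterified without amine base (decanoic anhydride, Sc(OTf)3 cat., CH2Cl2, −20 °C) to avoid the base-induced furanone closure of α′-hydroxy ynones, giving 12.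

3. Step 6. Once the secondary hydroxyl is free, the decanoyl group may migrate from the tertiary to the secondary oxygen, or the hydroxyl may close onto the butynone by 6-endo oxa-Michael addition during isolation.
Fallback, from 12 directly to 14: oxidative desilylation with Jones reagent (CrO3, H2SO4, acetone, 0 °C) cleaves the silyl ether and oxidises the carbinol in the same acidic, oxidising medium, so the free β-hydroxy ynone is never isolated and never meets a base; no new compound arises (F0).

**Further compounds**

F1 | step 8 | (1E,4S)-1-(dimethylamino)-4-methyl-3,5-dioxooct-1-en-6-yn-4-yl decanoate | CCCCCCCCCC(=O)O[C@](C)(C(=O)C#CC)C(=O)/C=C/N(C)C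
F2 | step 8 | (1R)-3-[(dimethylamino)methylidene]-1,4-dimethyl-2,6-dioxocyclohex-4-en-1-yl decanoate | CCCCCCCCCC(=O)O[C@]1(C)C(=O)C=C(C)C(=CN(C)C)C1=O
F3 | step 8 | (1R)-3-(hydroxymethylidene)-1,4-dimethyl-2,6-dioxocyclohex-4-en-1-yl decanoate | CCCCCCCCCC(=O)O[C@]1(C)C(=O)C=C(C)C(=CO)C1=O
F4 | step 5 | (5S)-5-hydroxy-5-methyl-6-(triethylsilyloxy)-8-(trimethylsilyl)octa-2,7-diyn-4-one | C[C@@](C(O[Si](CC)(CC)CC)C#C[Si](C)(C)C)(O)C(=O)C#CC
F0 | step 6 | none | none
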